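## Structural features

The target is a cis-fused decalin of the labdane type (ring A: C1–C5 and C10; ring B: C5–C10) with a tetrasubstituted C8=C9 alkene. C8 carries a methyl group and C9 a two-carbon chain (C11, C12) that ends in a β-substituted butenolide (C13–C16). Target numbering is kept for every intermediate, and β means the face of the C10 methyl group. Five stereocentres sit next to each other: quaternary C4 (α-methyl C18, β-acetoxymethyl C19), the ring-fusion methine C5 (β-H), quaternary C10 (β-methyl), the carbinol C6 (α-OH) beside C5, and the carbinol C2 (α-OH) between C4 and C10 on ring A; the absolute configuration is 2R,4S,5S,6S,10S. Fragile groups are the butenolide (base, hydride, organometallics), the primary acetate beside two free secondary hydroxyls (acyl migration, selective acylation), and the C8=C9 alkene, which is β,γ to any C6 carbonyl (drift into conjugation, epimerisation at C5) and competes with a furan for singlet oxygen. The real difficulty is the C4–C5–C10 array, two quaternary carbons across a cis ring fusion, together with the fact that an aromatic precursor of ring B holds no stereochemical information. The key step uses the 1,5-diene C4=C3–C2(O⁻)–C7–C6=C5 hidden in the C2-oxygen/C6-oxygen pattern: in a 2-alkenylbicyclo[2.2.2]octa-5,7-dien-2-ol (bridgeheads C7 and C10; bridges C1–C2, C5=C6, C8=C9) the C2–C7 bond is traded for C4–C5, which closes ring A onto ring B, sets C4 and C5 relative to C10 and leaves oxygen at C2 and C6.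

## Logic of the disconnections

35 is traced to 33 and then to 32 without cutting a skeletal bond: the lactone carbonyl C15 and the C16 methylene go back to the two α-carbons of a furan. A butenolide would not survive organometallic addition, KH or hydride, whereas the furan does, so the side chain can be in place from 8 onward. The forward steps must oxidise the furan in preference to the C8=C9 alkene and place the carbonyl on the α-carbon remote from the chain.

32 goes back to 31 and then to 29 by removing the C6–H and C2–H bonds, because both oxygens leave the key step at the carbonyl level (C2 ketone, C6 enol ether). The order is part of the plan: C2 is reduced in 29 while ring B is still a flat diene, and C6 is reduced only after that. Each reduction must deliver hydride to the β face, and the acid step between them must not move the alkene or epimerise C5.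

29 goes back to 27 by cutting the O19–acetyl bond. An ester cannot pass through steps 14 and 15, so a silyl ether is carried instead. The exchange is placed where C19–OH is the only hydroxyl in the molecule, which removes any need for selective acetylation.

27 goes back to 24 by cutting C4–C5 and restoring C2–C7. Ring A, the stereocentres C4 and C5 and the cis fusion all reduce to a rigid bicyclo[2.2.2]octadiene, and C4 becomes a question of alkene geometry. The forward step needs the right C2 epimer, a Z alkene, and a [3,3] shift that is faster than cycloreversion.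

24 goes back to 17 and 21 by cutting C2–C3. This is convergent, and the geometry of 21 comes from a directed carbometalation of 18. The addition must come from the enol-ether face of the ketone, with a non-basic nucleophile and without silyl migration.

17 goes back to 15 (two C1–O bonds) and 15 to 14 (separation of enantiomers). The methoxy groups are what is left of the masked quinone; removing them before step 15 keeps C1 unsubstituted next to the bond that forms. The resolution is placed at the first chiral compound, because neither partner of the cycloaddition is chiral.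

14 goes back to 12 and 13 by cutting C5–C10 and C6–C7 (retro-Diels–Alder). The bicycle with both bridgeheads and both unsaturated bridges comes from a flat dienone and a two-carbon alkyne. The forward step must put the alkyne CH on the methyl-bearing diene terminus and must run below the temperature at which 13 decomposes.

12 goes back to 11 (dearomatisation), 11 to 10 (phenol release), and 10 to 6 and 8 by cutting C9–C11 (cross-coupling through 9); 8 comes from 7. The coupling has to work on a bromide flanked by two methyl groups.

6 goes back through 5, 3 and 2 to 1. The new ring oxygen is brought in as a formyl group ortho to the phenol and then converted to C–O; protecting the original phenol first ensures that the methoxy group ends up next to the ring methyl and the free phenol next to the ring C–H, the pattern the dearomatisation needs.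

## Other disconnections considered

Alternative 1: The cut is through C5–C10 and C6–C7 of A1, leading to the open-chain triene A2 with a Z-alkenylboronate. Heating A2 would close rings A and B in one intramolecular Diels–Alder reaction and set C5, C6 and C10; oxidation of the C–B bond with retention would then give the 6α-alcohol.
- In its favour: C6 never passes through a ketone, so the β,γ-enone and the C5 epimerisation risk of 31 are avoided, and on this point it is better than the chosen plan. Absolute configuration would come from the C2 and C4 stereocentres of A2 and no resolution would be needed, which is also better. Acetate and butenolide can be present, so the endgame is shorter.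
- Against it: the diene terminus C10 is fully substituted, so one group must sit inside the s-cis diene, and C8 and C9 are substituted as well; such dienes react poorly. An alkenylboronate has no activating group. The cis fusion would depend on the folding of the tether, whereas the bicycle 24 fixes it by construction. A2 needs an acyclic quaternary stereocentre bearing a Z-alkenylboronate, which is long to make.
- Comparison: on mechanism both key steps are pericyclic, but the chosen one is anion-accelerated and runs near room temperature, while this one needs forcing heat. On step economy the alternative is probably longer before its key step and shorter after it.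

Alternative 2: The cut is through C6–C7 of A3 with C6–C9 reconnected, leading to the 2-alkenylcyclobutanol A4. The potassium alkoxide of A4 would undergo an alkoxide-driven 1,3-shift that expands the four-membered ring to ring B and forms C8=C9 and the C6 carbinol together.
- In its favour: the C5–C10 cis fusion is already present in the bicyclo[4.2.0] frame, the C6 oxygen appears at the alcohol level, and the alkoxide has no aromatic product to collapse to; on the last point it is the better of the two plans.
- Against it: such shifts can run through fragmentation and recombination in which C6 becomes trigonal, so the C6 configuration is not secured. A4 has two adjacent quaternary ring carbons (C9, C10) on a cyclobutane, which is hard to assemble. C2 is already at the alcohol level in A4 and would have to be set earlier.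
- Comparison: structurally it builds one ring and one stereocentre where the chosen step builds one ring and two. The furan endgame is the same as in the chosen plan (equal), and the step count is not lower.

Alternative 3: The cut is through C1–C10 of A5, leading to the cyclohexenol A6 with a tethered silyl enol ether. Me3SiOTf would ionise the C8 tertiary allylic alcohol, and the enol-ether carbon C1 would attack C10 of the allyl cation, closing ring A with the alkene left at C8=C9 and C2 as a ketone.
- In its favour: the conditions are mild enough to carry the acetate and the butenolide, so neither a protecting-group exchange nor a furan oxidation follows, and the C6 oxygen stereocentre is in place beforehand; the endgame economy is better than in the chosen plan.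
- Against it: C1 has to attack the more hindered allyl terminus to make quaternary C10; attack at C8 or loss of a proton to a diene compete; the cis fusion rests on face selection by the C5 substituent alone. A6 needs the contiguous C4 (quaternary), C5, C6 triad on a cyclohexene before the key step.
- Comparison: mechanistically it is a stepwise cationic closure with less built-in stereocontrol than the concerted shift of 24. It still ends at a C2 ketone, so the C2 reduction problem is the same as for 27 (equal).

Key step: step 15

Assumption: diene 12 and alkyne 13 are both achiral, so cycloadduct 14 must form as a racemate; the single enantiomer is secured by resolution at that stage (step 10). The C19 oxygen is carried as a triisopropylsilyl ether, not a smaller silyl ether.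

## Route

Step 1
Reactants: 1 4-bromo-3,5-dimethylphenol
Product: 2 3-bromo-6-hydroxy-2,4-dimethylbenzaldehyde
Conditions: MgCl2, Et3N, (CH2O)n, MeCN, reflux
Reagents that add atoms: paraformaldehyde (formaldehyde unit), C=O
Why: Magnesium-phenoxide-directed ortho-formylation (Casnati–Skattebøl type); the two ortho positions are equivalent by symmetry and the para position is blocked by bromine, so one aldehyde is expected.

Step 2
Reactants: 2 3-bromo-6-hydroxy-2,4-dimethylbenzaldehyde
Product: 3 3-bromo-6-(methoxymethoxy)-2,4-dimethylbenzaldehyde
Conditions: MOMCl, i-Pr2NEt, CH2Cl2, 0 °C to rt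
Reagents that add atoms: chloromethyl methyl ether, COCCl
Why: O-alkylation of the phenol to its methoxymethyl acetal; it keeps the original phenol oxygen distinct from the oxygen introduced in step 3.

Step 3
Reactants: 3 3-bromo-6-(methoxymethoxy)-2,4-dimethylbenzaldehyde
Product: 5 3-bromo-6-(methoxymethoxy)-2,4-dimethylphenol, via aryl formate 4 (not isolated)
Conditions: mCPBA, CH2Cl2, 0 °C to rt; aq. NaHCO3 wash; then K2CO3 (cat.), MeOH, rt
Reagents that add atoms: 3-chloroperoxybenzoic acid, OOC(=O)c1cccc(Cl)c1
Why: Baeyer–Villiger (Dakin-type) oxidation; the electron-rich aryl group migrates in preference to hydrogen to give the formate, which is cleaved by methanolysis.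

Step 4
Reactants: 5 3-bromo-6-(methoxymethoxy)-2,4-dimethylphenol
Product: 6 2-bromo-4-methoxy-5-(methoxymethoxy)-1,3-dimethylbenzene
Conditions: MeI, K2CO3, DMF, rt
Reagents that add atoms: iodomethane, CI
Why: Williamson methylation of the hindered phenol; the methoxy group now lies between the protected oxygen and a ring methyl, as the later dienone requires.

Step 5
Reactants: 7 furan-3-carbaldehyde
Product: 8 3-ethenylfuran
Conditions: Ph3PCH3Br, KOtBu, THF, 0 °C; co-distilled with THF and used as a solution
Reagents that add atoms: methyltriphenylphosphonium bromide, C[P+](c1ccccc1)(c1ccccc1)c1ccccc1.[Br-]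
Why: Wittig methylenation of an aromatic aldehyde; the volatile product is not concentrated.

Step 6
Reactants: 8 3-ethenylfuran; 6 2-bromo-4-methoxy-5-(methoxymethoxy)-1,3-dimethylbenzene
Product: 10 3-{2-[3-methoxy-4-(methoxymethoxy)-2,6-dimethylphenyl]ethyl}furan, via alkylborane 9 (not isolated)
Conditions: 9-BBN, THF, 0 °C to rt; then 6, Pd(OAc)2 (cat.), SPhos (cat.), K3PO4, THF/H2O, 65 °C
Reagents that add atoms: none
Why: Anti-Markovnikov hydroboration of the vinyl group (the furan ring is not hydroborated), then B-alkyl Suzuki–Miyaura coupling; the bulky electron-rich biaryl phosphine is chosen for a bromide with two ortho methyl groups.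

Step 7
Reactants: 10 3-{2-[3-methoxy-4-(methoxymethoxy)-2,6-dimethylphenyl]ethyl}furan
Product: 11 4-[2-(furan-3-yl)ethyl]-2-methoxy-3,5-dimethylphenol
Conditions: HCl (cat.), MeOH, rt
Reagents that add atoms: none
Why: Acid-catalysed acetal exchange; aryl methoxymethyl ethers cleave under dilute methanolic acid that a 3-alkylfuran tolerates.

Step 8
Reactants: 11 4-[2-(furan-3-yl)ethyl]-2-methoxy-3,5-dimethylphenol
Product: 12 4-[2-(furan-3-yl)ethyl]-6,6-dimethoxy-3,5-dimethylcyclohexa-2,4-dien-1-one
Conditions: PhI(OAc)2, MeOH, 0 °C; NaHCO3 work-up
Reagents that add atoms: methanol, CO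
Why: Oxidative dearomatisation of a 2-methoxyphenol with a hypervalent iodine reagent; methanol adds at the methoxy-bearing carbon to give the masked ortho-quinone. Substituents at C3, C4 and C5 of the dienone block its self-dimerisation, and the phenol is oxidised much faster than the furan.

Step 9
Reactants: 12 4-[2-(furan-3-yl)ethyl]-6,6-dimethoxy-3,5-dimethylcyclohexa-2,4-dien-1-one; 13 ethoxyacetylene
Product: 14 racemic 6-ethoxy-8-[2-(furan-3-yl)ethyl]-3,3-dimethoxy-4,7-dimethylbicyclo[2.2.2]octa-5,7-dien-2-one
Conditions: 13 (excess, solution in hexanes), toluene, sealed tube, 65 °C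
Reagents that add atoms: none
Why: Diels–Alder reaction with inverse electron demand between the electron-poor dienone and the ynol ether. The nucleophilic CH terminus bonds to the δ-carbon of the dienone (the methyl-bearing terminus, future C10) and the oxygen-bearing carbon to the α-carbon (future C7), which places the ethoxy group on C6. An alkyne has no endo/exo issue, so one racemic adduct is expected.

Step 10
Reactants: 14 racemic cycloadduct
Product: 15 (1S,4S)-6-ethoxy-8-[2-(furan-3-yl)ethyl]-3,3-dimethoxy-4,7-dimethylbicyclo[2.2.2]octa-5,7-dien-2-one
Conditions: preparative SFC, amylose tris(3,5-dimethylphenylcarbamate) stationary phase, CO2/MeOH, 35 °C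
Reagents that add atoms: none
Why: Resolution by chromatography on a chiral stationary phase at the first chiral intermediate, where the least material is lost; ketone, ketal and furan give the contacts needed for discrimination. The wanted enantiomer would be assigned by anomalous-dispersion crystallography of a derivative.

Step 11
Reactants: 15 (1S,4S)-dimethoxy ketone
Product: 17 (1S,4S)-6-ethoxy-8-[2-(furan-3-yl)ethyl]-4,7-dimethylbicyclo[2.2.2]octa-5,7-dien-2-one, via monomethoxy ketone 16 (not isolated)
Conditions: SmI2 (excess), THF/MeOH, −78 °C to 0 °C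
Reagents that add atoms: none
Why: Reductive cleavage of α-alkoxy ketone C–O bonds by divalent samarium (ketyl, loss of methoxide, protonation of the samarium enolate), run twice; enol ether, alkenes and furan are inert, and C1 becomes the unsubstituted methylene needed next to the bond formed in step 15.

Step 12
Reactants: 18 prop-2-yn-1-ol
Product: 20 (2Z)-3-iodo-2-methylprop-2-en-1-ol, via cyclic alkenylmagnesium alkoxide 19 (not isolated)
Conditions: MeMgBr, CuI (cat.), THF, −10 °C to rt; then I2, −78 °C to 0 °C
Reagents that add atoms: methylmagnesium bromide, C[Mg]Br; iodine, II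
Why: Alkoxide-directed anti-carbomagnesiation puts methyl on the internal carbon and magnesium on the terminal carbon in a five-membered chelate; iodinolysis with retention gives iodine cis to CH2OH (Z).

Step 13
Reactants: 20 (2Z)-3-iodo-2-methylprop-2-en-1-ol
Product: 21 {[(2Z)-3-iodo-2-methylprop-2-en-1-yl]oxy}tri(propan-2-yl)silane
Conditions: TIPSCl, imidazole, DMF, rt
Reagents that add atoms: chlorotri(propan-2-yl)silane, CC(C)[Si](Cl)(C(C)C)C(C)C
Why: Silylation of the primary alcohol; the bulky triisopropylsilyl group is chosen because in the Z series a smaller silyl group can shift from oxygen to the cis carbanion (step 14) or to the cis tertiary alkoxide (step 15).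

Step 14
Reactants: 17 (1S,4S)-bicyclic ketone; 21 Z-alkenyl iodide
Product: 24 (1R,2S,4S)-6-ethoxy-8-[2-(furan-3-yl)ethyl]-4,7-dimethyl-2-[(1Z)-2-methyl-3-{[tri(propan-2-yl)silyl]oxy}prop-1-en-1-yl]bicyclo[2.2.2]octa-5,7-dien-2-ol, via alkenyllithium 22 (not isolated), via alkenylcerium dichloride 23 (not isolated)
Conditions: 21, t-BuLi (2 equiv), Et2O, −78 °C; CeCl3, THF, −78 °C; then 17, −78 °C to −40 °C
Reagents that add atoms: none
Why: Iodine–lithium exchange with retention, transmetalation to the less basic organocerium (no enolisation of the ketone), then 1,2-addition that sets C2. The two faces of the carbonyl differ in the atom each unsaturated bridge carries next to bridgehead C7: an enol-ether oxygen (ethyl turned away) on one side, a methyl group on the other, and the oxophilic metal can pre-coordinate that oxygen, so attack should come from the enol-ether side and place the alkenyl group syn to C5=C6. The C2 epimer, if formed, is a diastereomer and is removed by chromatography.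

Step 15
Reactants: 24 (1R,2S,4S)-2-alkenylbicyclo[2.2.2]octa-5,7-dien-2-ol
Product: 27 (4S,5S,10S)-6-ethoxy-9-[2-(furan-3-yl)ethyl]-4α,8,10β-trimethyl-4β-({[tri(propan-2-yl)silyl]oxy}methyl)-5β-H-cis-decalin-6,8-dien-2-one, via potassium alkoxide 25 (not isolated), via potassium enolate 26 (not isolated)
Conditions: KH (oil-free), 18-crown-6, THF, 0 °C to rt; sat. aq. NH4Cl, −78 °C
Reagents that add atoms: none
Why: Deprotonation gives alkoxide 25, whose crown-separated O⁻ weakens C2–C7 and triggers a [3,3]-sigmatropic shift of the 1,5-diene C4=C3–C2–C7–C6=C5: C4–C5 forms as C2–C7 breaks, giving the C2 enolate 26, which is protonated to 27 on quench. The closest known reaction type is the anionic oxy-Cope rearrangement of 2-alkenylbicyclo[2.2.2]oct-5-en-2-ols to cis-decalin enolates. Ring A closes as a six-membered carbocycle by suprafacial bonding between two sp2 termini (alkene carbon C4 onto enol-ether carbon C5) through the boat-shaped six-centre array that the bicycle enforces, because the alkene can align with the breaking C2–C7 bond only when it lies over the C5=C6 bridge. C5 is bonded on the face of the enol ether that is turned towards the C1–C2 bridge, the bridge that also holds C1 on C10, so C4 and C1 end up cis on ring B and the fusion is cis by construction (5β-H, 10β-methyl). C4 is set by alkene geometry: in the boat the group cis to C2 (CH2OSi) lies over C10 and the trans group (methyl) points outwards, which gives 4β-CH2O and 4α-methyl, so the Z purity from step 12 is what is needed. The selectivity required is [3,3] shift over alkoxide-driven cycloreversion to an arene and over a 1,3-shift; it is favoured by the pre-organised boat, the low temperature, the unsubstituted C1 and a silyl group too bulky to move to the cis alkoxide. Only the C2 epimer with the alkenyl group over the enol-ether bridge can react this way, which is why step 14 had to deliver it. Absolute configuration is carried over from the resolved bridgeheads of 15.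

Step 16
Reactants: 27 silyl ether ketone
Product: 29 (4S,5S,10S)-19-acetoxy-6-ethoxy-9-[2-(furan-3-yl)ethyl]-4α,8,10β-trimethyl-5β-H-cis-decalin-6,8-dien-2-one, via C19 alcohol 28 (not isolated)
Conditions: TBAF, THF, 0 °C to rt; then Ac2O, pyridine, DMAP (cat.), 0 °C to rt
Reagents that add atoms: acetic anhydride, CC(=O)OC(C)=O
Why: Fluoride cleavage of the silyl ether and acetylation of the only hydroxyl in the molecule, so no selectivity between hydroxyls is needed; the dienol ether is stable to these basic conditions.

Step 17
Reactants: 29 keto acetate
Product: 31 (2R,4S,5S,10S)-19-acetoxy-9-[2-(furan-3-yl)ethyl]-2α-hydroxy-4α,8,10β-trimethyl-5β-H-cis-decal-8-en-6-one, via 2α-hydroxy dienol ether 30 (not isolated)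
Conditions: NaBH4, MeOH/THF, −20 °C; then aq. oxalic acid, THF, 0 °C
Reagents that add atoms: water, O
Why: Hydride addition to the C2 ketone, then hydrolysis of the 2-alkoxydiene by protonation at C7 to the β,γ-unsaturated C6 ketone. While ring B is a flat diene, ring A should prefer the chair with CH2OAc equatorial and the 4α-methyl and C9 axial on the α face (the other chair puts C19 syn-axial to the C10 methyl and C4 beside the C6 alkoxy group), so hydride enters from the β face and gives the 2α-alcohol; this is why C2 is reduced before the enol ether is opened. Cold dilute aqueous acid lets water trap the oxocarbenium ion before it can lose H-5 or drift to the conjugated enone.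

Step 18
Reactants: 31 hydroxy ketone
Product: 32 (2R,4S,5S,6S,10S)-19-acetoxy-9-[2-(furan-3-yl)ethyl]-4α,8,10β-trimethyl-5β-H-cis-decal-8-ene-2α,6α-diol
Conditions: NaBH4, CeCl3·7H2O, MeOH, −40 °C to 0 °C
Reagents that add atoms: none
Why: Luche-type 1,2-reduction; CeCl3 activates the hindered ketone and keeps the medium non-basic, so the alkene does not move into conjugation and the acetate survives. With the 2α-hydroxyl equatorial, ring A folds under the α face of ring B (C1 axial over C6), so hydride attacks the convex β face, the side of H-5 and the C10 methyl, and gives the 6α-alcohol.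

Step 19
Reactants: 32 furan diol
Product: 33 γ-hydroxybutenolide of 32 (5-hydroxy-4-substituted furan-2(5H)-one; two epimers at the hemiacetal carbon)
Conditions: O2, hν (visible), rose bengal (cat.), i-Pr2NEt, CH2Cl2, −78 °C
Reagents that add atoms: dioxygen, O=O
Why: [4+2] addition of singlet oxygen to the furan gives the 2,5-endoperoxide, and the hindered amine removes the proton on the unsubstituted, less hindered α-carbon (Kornblum–DeLaMare-type fragmentation), so the carbonyl ends up remote from the chain. A furan takes up singlet oxygen faster than a hindered ring alkene undergoes the ene reaction, and irradiation is stopped once 32 is consumed.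

Step 20
Reactants: 33 γ-hydroxybutenolide
Product: 35 [(1S,3R,4aS,8S,8aS)-3,8-dihydroxy-1,4a,6-trimethyl-5-[2-(5-oxo-2,5-dihydrofuran-3-yl)ethyl]-1,2,3,4,4a,7,8,8a-octahydronaphthalen-1-yl]methyl acetate, via hydroxy acid 34 (not isolated)
Conditions: NaBH4, EtOH, 0 °C; then 1 M HCl
Reagents that add atoms: none
Why: The hydroxybutenolide is in equilibrium with its open Z aldehyde acid; borohydride reduces the aldehyde to hydroxy acid 34, which lactonises on acidification to the butenolide. Short exposure at 0 °C spares the acetate and the conjugated lactone.

## Compound list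

1 | 4-bromo-3,5-dimethylphenol | Cc1cc(O)cc(C)c1Br | starting material
2 | 3-bromo-6-hydroxy-2,4-dimethylbenzaldehyde | Cc1cc(O)c(C=O)c(C)c1Br | intermediate
3 | 3-bromo-6-(methoxymethoxy)-2,4-dimethylbenzaldehyde | Cc1cc(OCOC)c(C=O)c(C)c1Br | intermediate
4 | 3-bromo-6-(methoxymethoxy)-2,4-dimethylphenyl formate | Cc1cc(OCOC)c(OC=O)c(C)c1Br | intermediate (not isolated)
5 | 3-bromo-6-(methoxymethoxy)-2,4-dimethylphenol | Cc1cc(OCOC)c(O)c(C)c1Br | intermediate
6 | 2-bromo-4-methoxy-5-(methoxymethoxy)-1,3-dimethylbenzene | Cc1cc(OCOC)c(OC)c(C)c1Br | intermediate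
7 | furan-3-carbaldehyde | O=Cc1ccoc1 | starting material
8 | 3-ethenylfuran | C=Cc1ccoc1 | intermediate
9 | 9-[2-(furan-3-yl)ethyl]-9-borabicyclo[3.3.1]nonane | C1CC2CCCC(C1)B2CCc1ccoc1 | intermediate (not isolated)
10 | 3-{2-[3-methoxy-4-(methoxymethoxy)-2,6-dimethylphenyl]ethyl}furan | Cc1cc(OCOC)c(OC)c(C)c1CCc1ccoc1 | intermediate
11 | 4-[2-(furan-3-yl)ethyl]-2-methoxy-3,5-dimethylphenol | Cc1cc(O)c(OC)c(C)c1CCc1ccoc1 | intermediate
12 | 4-[2-(furan-3-yl)ethyl]-6,6-dimethoxy-3,5-dimethylcyclohexa-2,4-dien-1-one | COC1(OC)C(=O)C=C(C)C(CCc2ccoc2)=C1C | intermediate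
13 | ethoxyacetylene (ethoxyethyne) | C#COCC | starting material
14 | racemic 6-ethoxy-8-[2-(furan-3-yl)ethyl]-3,3-dimethoxy-4,7-dimethylbicyclo[2.2.2]octa-5,7-dien-2-one | CCOC1=CC2(C)C(CCc3ccoc3)=C(C)C1C(=O)C2(OC)OC | intermediate
15 | (1S,4S)-6-ethoxy-8-[2-(furan-3-yl)ethyl]-3,3-dimethoxy-4,7-dimethylbicyclo[2.2.2]octa-5,7-dien-2-one | O=C1C(OC)(OC)[C@@]2(C)C=C(OCC)[C@@H]1C(C)=C2CCc3ccoc3 | intermediate
16 | (1S,4S)-6-ethoxy-8-[2-(furan-3-yl)ethyl]-3-methoxy-4,7-dimethylbicyclo[2.2.2]octa-5,7-dien-2-one (either C3 epimer) | O=C1C(OC)[C@@]2(C)C=C(OCC)[C@@H]1C(C)=C2CCc3ccoc3 | intermediate (not isolated)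
17 | (1S,4S)-6-ethoxy-8-[2-(furan-3-yl)ethyl]-4,7-dimethylbicyclo[2.2.2]octa-5,7-dien-2-one | O=C1C[C@@]2(C)C=C(OCC)[C@@H]1C(C)=C2CCc3ccoc3 | intermediate
18 | prop-2-yn-1-ol | C#CCO | starting material
19 | cyclic Z-alkenylmagnesium alkoxide (4-methyl-2,5-dihydro-1,2-oxamagnesole) | CC1=C[Mg]OC1 | intermediate (not isolated)
20 | (2Z)-3-iodo-2-methylprop-2-en-1-ol | OC/C(C)=C\I | intermediate
21 | {[(2Z)-3-iodo-2-methylprop-2-en-1-yl]oxy}tri(propan-2-yl)silane | CC(C)[Si](OC/C(C)=C\I)(C(C)C)C(C)C | intermediate
22 | (1Z)-2-methyl-3-{[tri(propan-2-yl)silyl]oxy}prop-1-en-1-yllithium | CC(C)[Si](OC/C(C)=C\[Li])(C(C)C)C(C)C | intermediate (not isolated)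
23 | (1Z)-2-methyl-3-{[tri(propan-2-yl)silyl]oxy}prop-1-en-1-ylcerium dichloride | CC(C)[Si](OC/C(C)=C\[Ce](Cl)Cl)(C(C)C)C(C)C | intermediate (not isolated)
24 | (1R,2S,4S)-6-ethoxy-8-[2-(furan-3-yl)ethyl]-4,7-dimethyl-2-[(1Z)-2-methyl-3-{[tri(propan-2-yl)silyl]oxy}prop-1-en-1-yl]bicyclo[2.2.2]octa-5,7-dien-2-ol (alkenyl group syn to the enol-ether bridge) | CC(C)[Si](OC/C(C)=C\[C@@]1(O)C[C@@]2(C)C=C(OCC)[C@@H]1C(C)=C2CCc3ccoc3)(C(C)C)C(C)C | intermediate
25 | potassium alkoxide of 24 | CC(C)[Si](OC/C(C)=C\[C@@]1([O-])C[C@@]2(C)C=C(OCC)[C@@H]1C(C)=C2CCc3ccoc3)(C(C)C)C(C)C.[K+] | intermediate (not isolated)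
26 | potassium C2 enolate (C2=C3) of 27 | CC(C)[Si](OC[C@@]1(C)C=C([O-])C[C@]2(C)C(CCc3ccoc3)=C(C)C=C(OCC)[C@H]12)(C(C)C)C(C)C.[K+] | intermediate (not isolated)
27 | (4S,5S,10S)-6-ethoxy-9-[2-(furan-3-yl)ethyl]-4α,8,10β-trimethyl-4β-({[tri(propan-2-yl)silyl]oxy}methyl)-5β-H-cis-decalin-6,8-dien-2-one | CC(C)[Si](OC[C@@]1(C)CC(=O)C[C@]2(C)C(CCc3ccoc3)=C(C)C=C(OCC)[C@H]12)(C(C)C)C(C)C | intermediate
28 | C19 alcohol of 27 (4β-hydroxymethyl) | OC[C@@]1(C)CC(=O)C[C@]2(C)C(CCc3ccoc3)=C(C)C=C(OCC)[C@H]12 | intermediate (not isolated)
29 | (4S,5S,10S)-19-acetoxy-6-ethoxy-9-[2-(furan-3-yl)ethyl]-4α,8,10β-trimethyl-5β-H-cis-decalin-6,8-dien-2-one | CC(=O)OC[C@@]1(C)CC(=O)C[C@]2(C)C(CCc3ccoc3)=C(C)C=C(OCC)[C@H]12 | intermediate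
30 | 2α-alcohol of 29 (2R; dienol ether intact) | CC(=O)OC[C@@]1(C)C[C@H](O)C[C@]2(C)C(CCc3ccoc3)=C(C)C=C(OCC)[C@H]12 | intermediate (not isolated)
31 | (2R,4S,5S,10S)-19-acetoxy-9-[2-(furan-3-yl)ethyl]-2α-hydroxy-4α,8,10β-trimethyl-5β-H-cis-decal-8-en-6-one | CC(=O)OC[C@@]1(C)C[C@H](O)C[C@]2(C)C(CCc3ccoc3)=C(C)CC(=O)[C@H]12 | intermediate
32 | (2R,4S,5S,6S,10S)-19-acetoxy-9-[2-(furan-3-yl)ethyl]-4α,8,10β-trimethyl-5β-H-cis-decal-8-ene-2α,6α-diol | CC(=O)OC[C@@]1(C)C[C@H](O)C[C@]2(C)C(CCc3ccoc3)=C(C)C[C@H](O)[C@H]12 | intermediate
33 | γ-hydroxybutenolide of 32: side chain 2-(2-hydroxy-5-oxo-2,5-dihydrofuran-3-yl)ethyl (hemiacetal epimers) | CC(=O)OC[C@@]1(C)C[C@H](O)C[C@]2(C)C(CCC3=CC(=O)OC3O)=C(C)C[C@H](O)[C@H]12 | intermediate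
34 | hydroxy acid: side chain (3Z)-4-carboxy-3-(hydroxymethyl)but-3-en-1-yl | CC(=O)OC[C@@]1(C)C[C@H](O)C[C@]2(C)C(CC/C(CO)=C/C(O)=O)=C(C)C[C@H](O)[C@H]12 | intermediate (not isolated)
35 | [(1S,3R,4aS,8S,8aS)-3,8-dihydroxy-1,4a,6-trimethyl-5-[2-(5-oxo-2,5-dihydrofuran-3-yl)ethyl]-1,2,3,4,4a,7,8,8a-octahydronaphthalen-1-yl]methyl acetate | CC(=O)OC[C@@]1(C)C[C@H](O)C[C@]2(C)C(CCC3=CC(=O)OC3)=C(C)C[C@H](O)[C@H]12 | target

## Step count and least certain steps

Total: 20 steps. Longest linear sequence: 17 steps (1 to 35 through steps 1–4, 6–11 and 14–20); steps 5, 12 and 13 are branches.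

Step 15 (key step). The alkoxide may expel the C1–C2 bridge as an enolate and leave an arene (alkoxide-accelerated cycloreversion), or undergo a 1,3-shift, because the bicyclooctadienolate has an aromatic product within reach and the C4 terminus is fully substituted and slow to bond. Fallback: keep both methoxy groups through the rearrangement. Setting out from 15, addition of 23 should give the 3,3-dimethoxy carbinol F1; KH with 18-crown-6 should then give the 1,1-dimethoxy cis-decalin-2-one F2, the substrate pattern for which this rearrangement is best documented, and the enolate that cycloreversion would expel is a donor-only trioxygenated alkene, a poorer leaving fragment. SmI2 in THF/MeOH removes both methoxy groups and the route is rejoined at 27. The cost is a more crowded C1 next to the forming bond.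

Step 14. Facial selectivity at the ketone may be poor, because the two unsaturated bridges differ only in an oxygen against a methyl group beside C7. Fallback: relay the selectivity through C1. Setting out from 15, SmI2 (2 equiv) at −78 °C should stop at the monomethoxy ketone F3, the samarium enolate being protonated at C1 from the side of C5–H so that the methoxy group lies syn to the C8=C9 bridge. Reagent 23 then adds anti to the neighbouring methoxy group, that is, from the enol-ether face, to give carbinol F4. The rearrangement of F4 gives the 1α-methoxy ketone F5, and a second SmI2 treatment returns to the route at 27.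

Step 9. The cycloaddition may be too slow at the hindered methyl-bearing diene terminus, while 13 decomposes to ketene and ethylene on stronger heating and is consumed by traces of acid. Fallback: use the more nucleophilic 1,1-diethoxyethene as a two-carbon partner. Setting out from 12, cycloaddition at rt to 40 °C should give the racemic 6,6-diethoxy adduct F6 with the same regiochemistry; Me3SiOTf with i-Pr2NEt then removes ethanol towards C5 (C7 is a bridgehead) and the route is rejoined at 14.

Step 17. Hydride may enter from the α face if the ring-A chair with axial C19 reacts, giving the 2β-alcohol; the two faces of C2 are each flanked by two 1,3-substituents and the preference rests on a conformational argument. Fallback: invert at C2. Setting out from 29, the same reduction and hydrolysis would give the 2β-epimer F7; Mitsunobu reaction with chloroacetic acid (PPh3, diisopropyl azodicarboxylate, toluene) gives the 2α-chloroacetate F8, the hindered C6 ketone being inert, and thiourea with NaHCO3 in EtOH removes the chloroacetyl group without touching the acetate, returning to the route at 31.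

Step 19. Ene reaction of singlet oxygen at the C8=C9 alkene, or over-oxidation, may compete with furan oxidation. Fallback: an oxidation that cannot touch the alkene. Setting out from 32, C–H borylation with [Ir(OMe)(cod)]2, 4,4′-di-tert-butyl-2,2′-bipyridine and bis(pinacolato)diboron should occur at the furan α-carbon remote from the chain to give boronate F9. NaBO3 in THF/H2O oxidises the C–B bond, and the resulting 2-hydroxyfuran tautomerises to the conjugated butenolide, which rejoins the route at 35 and makes step 20 unnecessary.

## Further compounds

F1 | step 15 | 3,3-dimethoxy analogue of 24 (same configuration at C1, C2 and C4 of the bicycle) | CC(C)[Si](OC/C(C)=C\[C@@]1(O)C(OC)(OC)[C@@]2(C)C=C(OCC)[C@@H]1C(C)=C2CCc3ccoc3)(C(C)C)C(C)C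
F2 | step 15 | 1,1-dimethoxy analogue of 27 | CC(C)[Si](OC[C@@]1(C)CC(=O)C(OC)(OC)[C@]2(C)C(CCc3ccoc3)=C(C)C=C(OCC)[C@H]12)(C(C)C)C(C)C
F3 | step 14 | monomethoxy ketone, methoxy group syn to the C8=C9 bridge | O=C1[C@H](OC)[C@@]2(C)C=C(OCC)[C@@H]1C(C)=C2CCc3ccoc3
F4 | step 14 | 3-methoxy analogue of 24, methoxy group syn to the C8=C9 bridge | CC(C)[Si](OC/C(C)=C\[C@@]1(O)[C@H](OC)[C@@]2(C)C=C(OCC)[C@@H]1C(C)=C2CCc3ccoc3)(C(C)C)C(C)C
F5 | step 14 | 1α-methoxy analogue of 27 | CC(C)[Si](OC[C@@]1(C)CC(=O)[C@H](OC)[C@]2(C)C(CCc3ccoc3)=C(C)C=C(OCC)[C@H]12)(C(C)C)C(C)C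
F6 | step 9 | racemic 6,6-diethoxy-8-[2-(furan-3-yl)ethyl]-3,3-dimethoxy-4,7-dimethylbicyclo[2.2.2]oct-7-en-2-one | CCOC1(OCC)CC2(C)C(CCc3ccoc3)=C(C)C1C(=O)C2(OC)OC
F7 | step 17 | 2β-epimer of 31 | CC(=O)OC[C@@]1(C)C[C@@H](O)C[C@]2(C)C(CCc3ccoc3)=C(C)CC(=O)[C@H]12
F8 | step 17 | 2α-chloroacetate of 31 | CC(=O)OC[C@@]1(C)C[C@H](OC(=O)CCl)C[C@]2(C)C(CCc3ccoc3)=C(C)CC(=O)[C@H]12
F9 | step 19 | 5-(pinacolatoboryl)furan derived from 32 | CC(=O)OC[C@@]1(C)C[C@H](O)C[C@]2(C)C(CCc3coc(B4OC(C)(C)C(C)(C)O4)c3)=C(C)C[C@H](O)[C@H]12
A1 | alternative 1 | cis-decalin C6 pinacol boronate | CC(=O)OC[C@@]1(C)C[C@H](O[Si](C)(C)C(C)(C)C)C[C@]2(C)C(CCC3=CC(=O)OC3)=C(C)C[C@H](B4OC(C)(C)C(C)(C)O4)[C@H]12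
A2 | alternative 1 | open-chain triene with Z-alkenylboronate | CC(=O)OC[C@](C)(/C=C\B1OC(C)(C)C(C)(C)O1)C[C@H](O[Si](C)(C)C(C)(C)C)C/C(C)=C(\CCC1=CC(=O)OC1)C(C)=C
A3 | alternative 2 | cis-decalin C6 alcohol | CC[Si](CC)(CC)OC[C@@]1(C)C[C@H](O[Si](C)(C)C(C)(C)C)C[C@]2(C)C(CCc3ccoc3)=C(C)C[C@H](O)[C@H]12
A4 | alternative 2 | cis-fused bicyclo[4.2.0]octane: C6 cyclobutanol with isopropenyl and furylethyl groups on C9 | CC[Si](CC)(CC)OC[C@@]1(C)C[C@H](O[Si](C)(C)C(C)(C)C)C[C@]2(C)[C@@](CCc3ccoc3)(C(C)=C)[C@H](O)[C@H]12
A5 | alternative 3 | cis-decalin C2 ketone | CC(=O)OC[C@@]1(C)CC(=O)C[C@]2(C)C(CCC3=CC(=O)OC3)=C(C)C[C@H](O[Si](C)(C)C(C)(C)C)[C@H]12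
A6 | alternative 3 | cyclohex-2-en-1-ol (C8 carbinol, either epimer) with silyl enol ether tether on C5 | CC(=O)OC[C@@](C)(CC(=C)O[Si](C)(C)C)[C@H]1[C@@H](O[Si](C)(C)C(C)(C)C)CC(C)(O)C(CCC2=CC(=O)OC2)=C1C
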